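The piperidine is disconnected at N1–C6 and C5–C6. The key step trades on the ring's N1–C6H2 unit: because C6 bears no substituent, this one ring atom can originate from CO, inserted at the terminal carbon of a but-3-enyl chain attached to the preformed C2 stereocentre. A single rhodium-catalysed cyclohydrocarbonylation should form both bonds and close the ring as an ene-carbamate. The precursor is the (R)-N-Boc-1-arylbut-3-enylamine of a 2,6-bis(benzyloxy)-4-methoxyphenyl ring, made by sulfinimine allylation. It also carries a spectator bromine at the carbon that becomes flavone C4a, which later allows acid-free acetylation before ring C is annulated.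

Key step: step 7

Remark: the benzylic carbon is (R) in the target string and, with ligands ranked N > aryl C > CH2 > H, stays (R) in every intermediate from 11 to 26.
Remark: the ring bromine takes no part in step 7; it is included because the 2,4,6-trioxygenated benzylic C–N bond and the Boc group are acid-labile, so the acetyl group is better introduced by halogen–metal exchange than by Friedel–Crafts chemistry.

Step 1
Reactants: 1 2,4,6-trihydroxybenzaldehyde; 2 iodomethane
Product: 3 2,6-dihydroxy-4-methoxybenzaldehyde
Conditions: MeI (1.05 equiv), KHCO3 (1.2 equiv), DMF, 40 °C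
Reagents that add atoms: iodomethane, CI
Why: Regioselective Williamson etherification: the 4-hydroxyl, para to the formyl group and not engaged in hydrogen bonding to the carbonyl, is the most acidic, so a hydrogencarbonate base should form mainly the 4-phenoxide and alkylation should stop after one methyl group.

Step 2
Reactants: 3 2,6-dihydroxy-4-methoxybenzaldehyde; 4 benzyl bromide
Product: 5 2,6-bis(benzyloxy)-4-methoxybenzaldehyde
Conditions: BnBr (2.4 equiv), K2CO3 (3 equiv), DMF, 70 °C
Reagents that add atoms: benzyl bromide, BrCc1ccccc1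
Why: Williamson etherification under carbonate/DMF conditions alkylates both ortho-hydroxyls, and benzyl is chosen because it tolerates the organometallic, mildly acidic and carbonylation steps and is removed later in the same hydrogenation that saturates the ring.

Step 3
Reactants: 5 2,6-bis(benzyloxy)-4-methoxybenzaldehyde; 6 N-bromosuccinimide
Product: 7 2,6-bis(benzyloxy)-3-bromo-4-methoxybenzaldehyde
Conditions: NBS (1.0 equiv), MeCN, 0 °C → rt
Reagents that add atoms: N-bromosuccinimide, O=C1CCC(=O)N1Br
Why: Electrophilic aromatic bromination: C3 (equivalent to C5) is ortho/para to three alkoxy groups and meta to the formyl group, so one equivalent of NBS should give the monobromide that serves as the handle for step 8.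

Step 4
Reactants: 7 2,6-bis(benzyloxy)-3-bromo-4-methoxybenzaldehyde; 8 (S)-tert-butanesulfinamide
Product: 9 (S)-N-[(E)-[2,6-bis(benzyloxy)-3-bromo-4-methoxyphenyl]methylidene]-2-methylpropane-2-sulfinamide
Conditions: Ti(OEt)4 (2 equiv), THF, 65 °C
Reagents that add atoms: (S)-tert-butanesulfinamide, CC(C)(C)[S@](=O)N
Why: Titanium-alkoxide-mediated sulfinimine condensation, in which Ti(OEt)4 acts as Lewis acid and water scavenger so that even the doubly ortho-substituted aldehyde should give the E-aldimine without affecting the sulfur stereocentre.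

Step 5
Reactants: 9 (S)-N-[(E)-[2,6-bis(benzyloxy)-3-bromo-4-methoxyphenyl]methylidene]-2-methylpropane-2-sulfinamide; 10 allyl bromide
Product: 11 (S)-N-[(1R)-1-[2,6-bis(benzyloxy)-3-bromo-4-methoxyphenyl]but-3-en-1-yl]-2-methylpropane-2-sulfinamide
Conditions: indium powder (1.5 equiv), allyl bromide (2 equiv), THF, 60 °C
Reagents that add atoms: allyl bromide, C=CCBr
Why: Indium-mediated Barbier-type allylation of an N-tert-butanesulfinyl aldimine, in which the allylindium reagent adds through a chair-like, metal-coordinated transition state to the Re face of the (S)-sulfinyl E-aldimine, which for an aryl aldimine sets the (R) carbinamine centre under auxiliary control.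

Step 6
Reactants: 11 (S)-N-[(1R)-1-[2,6-bis(benzyloxy)-3-bromo-4-methoxyphenyl]but-3-en-1-yl]-2-methylpropane-2-sulfinamide; 12 di-tert-butyl dicarbonate
Product: 14 tert-butyl N-[(1R)-1-[2,6-bis(benzyloxy)-3-bromo-4-methoxyphenyl]but-3-en-1-yl]carbamate, via amine hydrochloride 13 (not isolated)
Conditions: HCl (4 M in 1,4-dioxane, 2.5 equiv), MeOH, 0 °C, 30 min; evaporate; then Boc2O (1.3 equiv), Et3N (4 equiv), CH2Cl2, rt
Reagents that add atoms: di-tert-butyl dicarbonate, CC(C)(C)OC(=O)OC(=O)OC(C)(C)C
Why: Acidolysis of the N–S bond (the sulfinyl group leaves as its methyl ester) followed by N-acylation with Boc2O is the standard sulfinamide-to-carbamate exchange; neither event involves the C–N stereocentre, and the acid stage is kept cold and brief because the trialkoxybenzylic C–N bond is acid-sensitive.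

Step 7
Reactants: 14 tert-butyl N-[(1R)-1-[2,6-bis(benzyloxy)-3-bromo-4-methoxyphenyl]but-3-en-1-yl]carbamate; 15 carbon monoxide
Product: 18 tert-butyl (2R)-2-[2,6-bis(benzyloxy)-3-bromo-4-methoxyphenyl]-3,4-dihydro-2H-pyridine-1-carboxylate, via linear aldehyde 16 (not isolated), via cyclic hemiaminal 17 (not isolated)
Conditions: Rh(acac)(CO)2 (1 mol%), BIPHEPHOS (2 mol%), CO/H2 (1:1, 4 atm), toluene, 65 °C; then PPTS (5 mol%), 65 °C to complete dehydration
Reagents that add atoms: carbon monoxide, [C-]#[O+]
Why: Hydrometalation of the terminal alkene by the Rh–H species places rhodium on the terminal carbon, and migratory insertion of CO followed by H2 cleavage of the acyl–rhodium bond should release linear aldehyde 16, creating C5–C6. The carbamate N–H then adds to the formyl carbon (new N1–C6 bond) in a 6-exo-trig closure to hemiaminal 17, and loss of water through the N-acyliminium ion gives ene-carbamate 18; this is the established cyclohydrocarbonylation of homoallylic carbamates to six-membered ene-carbamates. No stereocentre is created in 18, since the hemiaminal carbon is transient, and C2, set in step 5, lies three atoms from the reacting alkene terminus and has no pathway to epimerise under these near-neutral conditions. The step needs linear rather than branched hydroformylation (a branched aldehyde would close to a methyl-substituted five-membered ring) and carbonylation rather than plain alkene hydrogenation; the first is secured by the unhindered monosubstituted alkene, insulated from the bulky aryl carbon by a CH2 group, together with the wide-bite-angle bisphosphite, the second by a modest pressure of 1:1 syngas. The aryl bromide, benzyl ethers and Boc group are expected to be inert to the rhodium hydride catalyst.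

Step 8
Reactants: 18 tert-butyl (2R)-2-[2,6-bis(benzyloxy)-3-bromo-4-methoxyphenyl]-3,4-dihydro-2H-pyridine-1-carboxylate; 19 N-methoxy-N-methylacetamide
Product: 21 tert-butyl (2R)-2-[3-acetyl-2,6-bis(benzyloxy)-4-methoxyphenyl]-3,4-dihydro-2H-pyridine-1-carboxylate, via aryllithium 20 (not isolated)
Conditions: n-BuLi (1.05 equiv), THF, −78 °C, 15 min; then MeC(O)N(OMe)Me (1.5 equiv), −78 → −20 °C; sat. aq NH4Cl
Reagents that add atoms: N-methoxy-N-methylacetamide, CON(C)C(C)=O
Why: Bromine–lithium exchange at −78 °C is far faster than deprotonation or attack on the carbamate, and the resulting aryllithium is acylated once by the Weinreb amide (Weinreb ketone synthesis), placing the acetyl group on the future C4a without any Lewis or Brønsted acid.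

Step 9
Reactants: 21 tert-butyl (2R)-2-[3-acetyl-2,6-bis(benzyloxy)-4-methoxyphenyl]-3,4-dihydro-2H-pyridine-1-carboxylate
Product: 22 tert-butyl (2R)-2-(3-acetyl-2,6-dihydroxy-4-methoxyphenyl)piperidine-1-carboxylate
Conditions: H2 (1 atm), 10 wt% palladium on carbon, EtOAc/MeOH, rt
Reagents that add atoms: none
Why: Heterogeneous catalytic hydrogenation should saturate the electron-rich C5=C6 bond of the ene-carbamate and hydrogenolyse both benzyl ethers, while the Boc group, the aryl ketone and the hindered benzylic C–N bond are expected to persist under neutral conditions at one atmosphere.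

Step 10
Reactants: 22 tert-butyl (2R)-2-(3-acetyl-2,6-dihydroxy-4-methoxyphenyl)piperidine-1-carboxylate; 23 benzoyl chloride
Product: 24 tert-butyl (2R)-2-[2,6-dihydroxy-4-methoxy-3-(3-oxo-3-phenylpropanoyl)phenyl]piperidine-1-carboxylate
Conditions: LiN(SiMe3)2 (4.2 equiv), THF, −78 → −10 °C; then PhCOCl (1.05 equiv), −78 °C → rt; sat. aq NH4Cl
Reagents that add atoms: benzoyl chloride, O=C(Cl)c1ccccc1
Why: Direct Baker–Venkataraman-type C-benzoylation (crossed Claisen condensation of a polyanion): excess amide base forms the diphenoxide–enolate, whose enolate carbon is the most nucleophilic site, so the 1,3-diketone should form without prior O-protection and without acid.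

Step 11
Reactants: 24 tert-butyl (2R)-2-[2,6-dihydroxy-4-methoxy-3-(3-oxo-3-phenylpropanoyl)phenyl]piperidine-1-carboxylate
Product: 26 7-hydroxy-5-methoxy-2-phenyl-8-[(2R)-piperidin-2-yl]-4H-chromen-4-one, via N-deprotected diketone hydrochloride 25 (not isolated)
Conditions: HCl (4 M in 1,4-dioxane), 0 °C → rt; then aq NaHCO3 to pH 8
Reagents that add atoms: none
Why: Acidolytic Boc cleavage runs together with acid-catalysed cyclodehydration of the o-hydroxyaryl 1,3-diketone, in which the only hydroxyl ortho to the acyl group adds to the benzoyl carbonyl and water is lost to form the 4-pyranone ring C; keeping the mixture protonated and at or below room temperature guards the benzylic C2 centre against retro-Mannich or quinone-methide racemisation.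

Compound list
1 | 2,4,6-trihydroxybenzaldehyde | O=Cc1c(O)cc(O)cc1O | starting material
2 | iodomethane | CI | starting material
3 | 2,6-dihydroxy-4-methoxybenzaldehyde | COc1cc(O)c(C=O)c(O)c1 | intermediate
4 | benzyl bromide | BrCc1ccccc1 | starting material
5 | 2,6-bis(benzyloxy)-4-methoxybenzaldehyde | COc1cc(OCc2ccccc2)c(C=O)c(OCc2ccccc2)c1 | intermediate
6 | N-bromosuccinimide | O=C1CCC(=O)N1Br | starting material
7 | 2,6-bis(benzyloxy)-3-bromo-4-methoxybenzaldehyde | COc1cc(OCc2ccccc2)c(C=O)c(OCc2ccccc2)c1Br | intermediate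
8 | (S)-tert-butanesulfinamide | CC(C)(C)[S@](=O)N | starting material
9 | (S)-N-[(E)-[2,6-bis(benzyloxy)-3-bromo-4-methoxyphenyl]methylidene]-2-methylpropane-2-sulfinamide | CC(C)(C)[S@](=O)/N=C/c1c(OCc2ccccc2)cc(OC)c(Br)c1OCc3ccccc3 | intermediate
10 | allyl bromide | C=CCBr | starting material
11 | (S)-N-[(1R)-1-[2,6-bis(benzyloxy)-3-bromo-4-methoxyphenyl]but-3-en-1-yl]-2-methylpropane-2-sulfinamide | CC(C)(C)[S@](=O)N[C@H](CC=C)c1c(OCc2ccccc2)cc(OC)c(Br)c1OCc3ccccc3 | intermediate
12 | di-tert-butyl dicarbonate | CC(C)(C)OC(=O)OC(=O)OC(C)(C)C | starting material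
13 | (1R)-1-[2,6-bis(benzyloxy)-3-bromo-4-methoxyphenyl]but-3-en-1-amine hydrochloride | Cl.N[C@H](CC=C)c1c(OCc2ccccc2)cc(OC)c(Br)c1OCc3ccccc3 | intermediate (not isolated)
14 | tert-butyl N-[(1R)-1-[2,6-bis(benzyloxy)-3-bromo-4-methoxyphenyl]but-3-en-1-yl]carbamate (key-step precursor) | COc1cc(OCc2ccccc2)c([C@H](NC(=O)OC(C)(C)C)CC=C)c(OCc2ccccc2)c1Br | intermediate
15 | carbon monoxide | [C-]#[O+] | starting material
16 | tert-butyl N-[(1R)-1-[2,6-bis(benzyloxy)-3-bromo-4-methoxyphenyl]-5-oxopentyl]carbamate | COc1cc(OCc2ccccc2)c([C@H](NC(=O)OC(C)(C)C)CCCC=O)c(OCc2ccccc2)c1Br | intermediate (not isolated)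
17 | tert-butyl (2R)-2-[2,6-bis(benzyloxy)-3-bromo-4-methoxyphenyl]-6-hydroxypiperidine-1-carboxylate (both C6 epimers) | COc1cc(OCc2ccccc2)c([C@H]2CCCC(O)N2C(=O)OC(C)(C)C)c(OCc2ccccc2)c1Br | intermediate (not isolated)
18 | tert-butyl (2R)-2-[2,6-bis(benzyloxy)-3-bromo-4-methoxyphenyl]-3,4-dihydro-2H-pyridine-1-carboxylate (key-step product) | COc1cc(OCc2ccccc2)c([C@H]2CCC=CN2C(=O)OC(C)(C)C)c(OCc2ccccc2)c1Br | intermediate
19 | N-methoxy-N-methylacetamide | CON(C)C(C)=O | starting material
20 | tert-butyl (2R)-2-[2,6-bis(benzyloxy)-3-lithio-4-methoxyphenyl]-3,4-dihydro-2H-pyridine-1-carboxylate | COc1cc(OCc2ccccc2)c([C@H]2CCC=CN2C(=O)OC(C)(C)C)c(OCc2ccccc2)c1[Li] | intermediate (not isolated)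
21 | tert-butyl (2R)-2-[3-acetyl-2,6-bis(benzyloxy)-4-methoxyphenyl]-3,4-dihydro-2H-pyridine-1-carboxylate | COc1cc(OCc2ccccc2)c([C@H]2CCC=CN2C(=O)OC(C)(C)C)c(OCc2ccccc2)c1C(C)=O | intermediate
22 | tert-butyl (2R)-2-(3-acetyl-2,6-dihydroxy-4-methoxyphenyl)piperidine-1-carboxylate | COc1cc(O)c([C@H]2CCCCN2C(=O)OC(C)(C)C)c(O)c1C(C)=O | intermediate
23 | benzoyl chloride | O=C(Cl)c1ccccc1 | starting material
24 | tert-butyl (2R)-2-[2,6-dihydroxy-4-methoxy-3-(3-oxo-3-phenylpropanoyl)phenyl]piperidine-1-carboxylate | COc1cc(O)c([C@H]2CCCCN2C(=O)OC(C)(C)C)c(O)c1C(=O)CC(=O)c3ccccc3 | intermediate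
25 | 1-[2,4-dihydroxy-6-methoxy-3-[(2R)-piperidin-2-yl]phenyl]-3-phenylpropane-1,3-dione hydrochloride | Cl.COc1cc(O)c([C@H]2CCCCN2)c(O)c1C(=O)CC(=O)c3ccccc3 | intermediate (not isolated)
26 | 7-hydroxy-5-methoxy-2-phenyl-8-[(2R)-piperidin-2-yl]-4H-chromen-4-one (CNP0140822.1) | COc1cc(O)c([C@H]2CCCCN2)c2oc(-c3ccccc3)cc(=O)c12 | target

Total step count: 11. Longest linear sequence: 11 steps (1 → 26).

Steps most likely to fail

1. Step 7. The hydroformylation may be slow at the hindered substrate, leak to the branched aldehyde or to simple alkene hydrogenation, or stall at the hemiaminal. Fallback: setting out from 14, N-allylation (NaH, allyl bromide 10, DMF, 0 °C → rt) would give tert-butyl N-allyl-N-[(1R)-1-[2,6-bis(benzyloxy)-3-bromo-4-methoxyphenyl]but-3-en-1-yl]carbamate F1. Ring-closing metathesis (second-generation Grubbs catalyst, CH2Cl2, 40 °C) would then close the same six-membered ring as tert-butyl (2R)-2-[2,6-bis(benzyloxy)-3-bromo-4-methoxyphenyl]-3,6-dihydro-2H-pyridine-1-carboxylate F2, with C6 now coming from allyl bromide. Bromine–lithium exchange and Weinreb acylation as in step 8 would give tert-butyl (2R)-2-[3-acetyl-2,6-bis(benzyloxy)-4-methoxyphenyl]-3,6-dihydro-2H-pyridine-1-carboxylate F3. The hydrogenation of step 9 removes the difference in double-bond position, so the route is rejoined at 22.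

2. Step 8. Deprotonation at the vinylic C6–H or the benzylic C2–H (the latter eroding the stereocentre), attack of the organolithium on the carbamate, or enolisation of the Weinreb amide by the hindered aryllithium (returning debrominated material) may compete with acylation. Fallback: setting out from 18, Stille coupling with tributyl(1-ethoxyvinyl)stannane (Pd(PPh3)4, toluene, 100 °C) would give tert-butyl (2R)-2-[2,6-bis(benzyloxy)-3-(1-ethoxyvinyl)-4-methoxyphenyl]-3,4-dihydro-2H-pyridine-1-carboxylate F4. Brief hydrolysis of the far more acid-labile aryl enol ether (oxalic acid, wet THF, 0 °C) would unveil the methyl ketone and rejoin the route at 21 without any organolithium.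

3. Step 5. Facial selectivity of allyl transfer may be poor if the two ortho ether oxygens compete for indium, and addition to the doubly ortho-substituted aldimine may be sluggish. Fallback: setting out from aldehyde 7, three-component aminoallylation with ammonia and allylboronic acid pinacol ester (NH3 in MeOH, rt) would give racemic 1-[2,6-bis(benzyloxy)-3-bromo-4-methoxyphenyl]but-3-en-1-amine F5. Boc2O/Et3N would convert it into racemic tert-butyl N-[1-[2,6-bis(benzyloxy)-3-bromo-4-methoxyphenyl]but-3-en-1-yl]carbamate F6, and preparative chromatography on a chiral stationary phase would supply the (R)-enantiomer, rejoining the route at 14.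

Further compounds
F1 | step 7 | tert-butyl N-allyl-N-[(1R)-1-[2,6-bis(benzyloxy)-3-bromo-4-methoxyphenyl]but-3-en-1-yl]carbamate | COc1cc(OCc2ccccc2)c([C@H](N(CC=C)C(=O)OC(C)(C)C)CC=C)c(OCc2ccccc2)c1Br
F2 | step 7 | tert-butyl (2R)-2-[2,6-bis(benzyloxy)-3-bromo-4-methoxyphenyl]-3,6-dihydro-2H-pyridine-1-carboxylate | COc1cc(OCc2ccccc2)c([C@H]2CC=CCN2C(=O)OC(C)(C)C)c(OCc2ccccc2)c1Br
F3 | step 7 | tert-butyl (2R)-2-[3-acetyl-2,6-bis(benzyloxy)-4-methoxyphenyl]-3,6-dihydro-2H-pyridine-1-carboxylate | COc1cc(OCc2ccccc2)c([C@H]2CC=CCN2C(=O)OC(C)(C)C)c(OCc2ccccc2)c1C(C)=O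
F4 | step 8 | tert-butyl (2R)-2-[2,6-bis(benzyloxy)-3-(1-ethoxyvinyl)-4-methoxyphenyl]-3,4-dihydro-2H-pyridine-1-carboxylate | COc1cc(OCc2ccccc2)c([C@H]2CCC=CN2C(=O)OC(C)(C)C)c(OCc2ccccc2)c1C(=C)OCC
F5 | step 5 | racemic 1-[2,6-bis(benzyloxy)-3-bromo-4-methoxyphenyl]but-3-en-1-amine | NC(CC=C)c1c(OCc2ccccc2)cc(OC)c(Br)c1OCc3ccccc3
F6 | step 5 | racemic tert-butyl N-[1-[2,6-bis(benzyloxy)-3-bromo-4-methoxyphenyl]but-3-en-1-yl]carbamate | COc1cc(OCc2ccccc2)c(C(NC(=O)OC(C)(C)C)CC=C)c(OCc2ccccc2)c1Br
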